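**Plan**

- Locants: flavone 1 is the 5‑hydroxy‑7‑methoxy‑2,3‑diarylchromone; flavone 2 is the 5,7‑dihydroxyflavone whose C2 sits para to OMe on the linking anisole ring. The target has no stereocentre.
- Retrosynthesis: the three benzyl ethers come off last. Flavone 2 is cut at O1–C2 and C2–C3 (chalcone from an aryl aldehyde and a dibenzylated phloroacetophenone), and the formyl carbon at its aryl–C bond (aryl bromide).
- Ring A of flavone 1 (C4a, C5–C8, C8a) has 5‑OH peri to the C4 carbonyl and 7‑OMe meta to it. A ketene carbonyl carbon (C5) and the OMe‑bearing carbon of methoxyacetylene (C7) leave exactly this pattern, so the ring is cut at C8a–C8, C7–C8, C5–C6 and C4a–C5, back to a 6‑diazoacetyl‑2,3‑diaryl‑4‑pyranone and methoxyacetylene.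
- The pyranone (own numbering) is cut at O1–C6 and C5–C6 (oxalate Claisen, cyclodehydration), C3–C4 (C‑acetylation) and C2–aryl (Weinreb ketone synthesis).
- Forward: ring C of flavone 1 first, then its ring A by benzannulation, then ring C of flavone 2. The E chalcone alkene and the racemic sp3 carbons of transient intermediates are erased on the way.

Key step: step 8

Assumption: 1‑[2,4‑bis(benzyloxy)‑6‑hydroxyphenyl]ethan‑1‑one (23) is taken as a catalogue compound, whereas methoxyacetylene is too volatile and labile to be stocked and is made in step 7.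

**Step 1**
Reactants: 1 2-(5-bromo-2-methoxyphenyl)acetic acid
Product: 3 2-(5-bromo-2-methoxyphenyl)-N-methoxy-N-methylacetamide, via acyl imidazole 2 (not isolated)
Conditions: CDI, CH2Cl2, rt; then MeNHOMe·HCl, rt
Reagents that add atoms: N,O-dimethylhydroxylamine hydrochloride, CNOC.Cl
Why: Amide formation through the acyl imidazole (CDI coupling) is routine for arylacetic acids, and neither the aryl bromide nor the methyl ether takes part.

**Step 2**
Reactants: 4 1-(benzyloxy)-4-bromobenzene; 3 2-(5-bromo-2-methoxyphenyl)-N-methoxy-N-methylacetamide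
Product: 6 1-[4-(benzyloxy)phenyl]-2-(5-bromo-2-methoxyphenyl)ethan-1-one, via aryl Grignard reagent 5 (not isolated)
Conditions: 4, Mg, THF, 45 °C; then 3, THF, 0 °C; aq. HCl
Reagents that add atoms: none
Why: Weinreb ketone synthesis, in which the N‑methoxy‑N‑methylamide accepts only one equivalent of the aryl Grignard reagent, the aryl bromide of 3 does not exchange with an arylmagnesium halide at 0 °C, and an excess of 5 covers any loss to enolisation.

**Step 3**
Reactants: 6 1-[4-(benzyloxy)phenyl]-2-(5-bromo-2-methoxyphenyl)ethan-1-one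
Product: 7 1-[4-(benzyloxy)phenyl]-2-(5-bromo-2-methoxyphenyl)butane-1,3-dione
Conditions: AcCl, MgBr2·OEt2, i-Pr2NEt, CH2Cl2, rt
Reagents that add atoms: acetyl chloride, CC(=O)Cl
Why: Soft enolisation gives the magnesium enolate at the only enolisable position, and magnesium enolates are acylated on carbon (Claisen‑type C‑acylation of a ketone), the racemic, enolisable diketone being held as its magnesium chelate until work‑up.

**Step 4**
Reactants: 7 1-[4-(benzyloxy)phenyl]-2-(5-bromo-2-methoxyphenyl)butane-1,3-dione; 8 diethyl oxalate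
Product: 10 ethyl 6-[4-(benzyloxy)phenyl]-5-(5-bromo-2-methoxyphenyl)-4-oxo-4H-pyran-2-carboxylate, via trioxo ester 9 (not isolated)
Conditions: LiN(i-Pr)2 (3.1 equiv), THF, −78 to −20 °C; 8, −78 °C; aq. HCl; then TsOH·H2O, toluene, 80 °C
Reagents that add atoms: none
Why: Twofold deprotonation of the β‑diketone makes its methyl carbon the nucleophile for a Claisen condensation with the oxalate, and acid then cyclodehydrates the 2,4,6‑trioxo ester to the only six‑membered ring it can form, the 4‑pyranone (classical comanic ester synthesis).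

**Step 5**
Reactants: 10 ethyl 6-[4-(benzyloxy)phenyl]-5-(5-bromo-2-methoxyphenyl)-4-oxo-4H-pyran-2-carboxylate
Product: 11 6-[4-(benzyloxy)phenyl]-5-(5-bromo-2-methoxyphenyl)-4-oxo-4H-pyran-2-carboxylic acid
Conditions: LiOH·H2O (1.2 equiv), THF/H2O, 0 °C; then aq. HCl
Reagents that add atoms: lithium hydroxide, [Li+].[OH-]
Why: Saponification of the activated ester next to the ring oxygen should be much faster than hydroxide attack on the pyranone at 0 °C with a small excess of base, as in the hydrolysis of chromone‑2‑carboxylates.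

**Step 6**
Reactants: 11 6-[4-(benzyloxy)phenyl]-5-(5-bromo-2-methoxyphenyl)-4-oxo-4H-pyran-2-carboxylic acid
Product: 13 2-[4-(benzyloxy)phenyl]-3-(5-bromo-2-methoxyphenyl)-6-(2-diazoacetyl)-4H-pyran-4-one, via acid chloride 12 (not isolated)
Conditions: (COCl)2, DMF (cat.), CH2Cl2, 0 °C to rt; then CH2N2 (3 equiv), Et2O/THF, 0 °C
Reagents that add atoms: diazomethane, C=[N+]=[N-]
Why: Acylation of diazomethane by an acid chloride (first stage of an Arndt–Eistert sequence) is the standard entry to diazomethyl ketones, a further equivalent of diazomethane removing the HCl so that no chloromethyl ketone forms.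

**Step 7**
Reactants: 14 chloroacetaldehyde dimethyl acetal (2-chloro-1,1-dimethoxyethane)
Product: 16 methoxyacetylene, via sodium methoxyacetylide 15 (not isolated)
Conditions: NaNH2 (3 equiv), liq. NH3, −33 °C; then aq. NaCl, −70 °C to rt, distil into cold ClCH2CH2Cl
Reagents that add atoms: none
Why: Sodium amide brings about twofold elimination (HCl and methanol) from the chloro acetal and holds the alkyne as its acetylide until the quench, which is the established preparation of alkoxyacetylenes.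

**Step 8**
Reactants: 13 2-[4-(benzyloxy)phenyl]-3-(5-bromo-2-methoxyphenyl)-6-(2-diazoacetyl)-4H-pyran-4-one; 16 methoxyacetylene
Product: 21 2-[4-(benzyloxy)phenyl]-3-(5-bromo-2-methoxyphenyl)-5-hydroxy-7-methoxy-4H-chromen-4-one, via pyranonylketene 17 (not isolated), via methoxycyclobutenone 18 (not isolated), via dienylketene 19 (not isolated), via cyclohexadienone 20 (not isolated)
Conditions: 16 (4 equiv), hν (440 nm LED), ClCH2CH2Cl, 5 °C, closed vessel; then 80 °C
Reagents that add atoms: none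
Why: Proposed new method: 440 nm light excites only the diazo ketone, N2 leaves and the pyranonyl group shifts to the carbene carbon (photo‑Wolff rearrangement, C8a–C8), ketene 17 adds methoxyacetylene in a thermal [2+2] cycloaddition (C5–C6 and C7–C8) to cyclobutenone 18, and at 80 °C 18 opens in a conrotatory 4π process to dienylketene 19, which closes onto C5 of the pyranone (C4a–C5) and enolises via 20 to the phenol. The closest known reaction type is the Danheiser benzannulation in its photo‑Wolff form, established for alkenyl, aryl and heteroaryl diazomethyl ketones with alkoxy‑ and siloxyalkynes but not for a ketene carried by a 4‑pyranone. Ring A, the only ring closed, is a six‑membered carbocycle formed by disrotatory 6π electrocyclisation; the ring opening of 18 is reversible, so the dienylketene geometry that cannot close is recycled. No stereocentre is created in 21, the sp3 carbons of 18 and 20 being transient. The step needs regiocontrol in the [2+2] event, and the polarised ynol ether provides it: its nucleophilic CH carbon bonds to the ketene carbonyl carbon, which places the former ketene oxygen at C5, peri to the C4 carbonyl, and OMe at C7. Closure can occur only at the single C–H carbon of the pyranone next to the ketene‑bearing carbon, and the long wavelength spares the diarylpyranone chromophore, the aryl bromide and the benzyl ether.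

**Step 9**
Reactants: 21 2-[4-(benzyloxy)phenyl]-3-(5-bromo-2-methoxyphenyl)-5-hydroxy-7-methoxy-4H-chromen-4-one
Product: 22 3-{2-[4-(benzyloxy)phenyl]-5-hydroxy-7-methoxy-4-oxo-4H-chromen-3-yl}-4-methoxybenzaldehyde
Conditions: Pd(OAc)2 (cat.), n-BuP(1-Ad)2, TMEDA, CO/H2 (1:1, 5 bar), toluene, 100 °C
Reagents that add atoms: carbon monoxide, [C-]#[O+]
Why: Palladium‑catalysed reductive carbonylation (formylation) of an aryl bromide, by oxidative addition to zerovalent palladium, CO insertion and hydrogenolysis of the acyl complex, is reliable for electron‑rich bromoarenes and under homogeneous conditions should leave the benzyl ether and the chromone untouched.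

**Step 10**
Reactants: 22 3-{2-[4-(benzyloxy)phenyl]-5-hydroxy-7-methoxy-4-oxo-4H-chromen-3-yl}-4-methoxybenzaldehyde; 23 1-[2,4-bis(benzyloxy)-6-hydroxyphenyl]ethan-1-one
Product: 24 (2E)-1-[2,4-bis(benzyloxy)-6-hydroxyphenyl]-3-(3-{2-[4-(benzyloxy)phenyl]-5-hydroxy-7-methoxy-4-oxo-4H-chromen-3-yl}-4-methoxyphenyl)prop-2-en-1-one
Conditions: KOH (aq.), EtOH/THF, rt
Reagents that add atoms: none
Why: Claisen–Schmidt condensation of the acetophenone enolate with the non‑enolisable aldehyde gives the E enone after dehydration, while the ionised 5‑OH of flavone 1 deactivates its 2,3‑disubstituted pyranone towards hydroxide.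

**Step 11**
Reactants: 24 (2E)-1-[2,4-bis(benzyloxy)-6-hydroxyphenyl]-3-(3-{2-[4-(benzyloxy)phenyl]-5-hydroxy-7-methoxy-4-oxo-4H-chromen-3-yl}-4-methoxyphenyl)prop-2-en-1-one
Product: 26 5,7-bis(benzyloxy)-2-(3-{2-[4-(benzyloxy)phenyl]-5-hydroxy-7-methoxy-4-oxo-4H-chromen-3-yl}-4-methoxyphenyl)-4H-chromen-4-one, via flavanone 25 (not isolated)
Conditions: I2 (10 mol %), DMSO, 130 °C
Reagents that add atoms: none
Why: Iodine‑catalysed oxidative cyclisation of a 2'‑hydroxychalcone in DMSO proceeds by oxa‑Michael closure to racemic flavanone 25 and its dehydrogenation by iodine, which DMSO regenerates from HI, and the catalytic amount of iodine limits ring iodination.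

**Step 12**
Reactants: 26 5,7-bis(benzyloxy)-2-(3-{2-[4-(benzyloxy)phenyl]-5-hydroxy-7-methoxy-4-oxo-4H-chromen-3-yl}-4-methoxyphenyl)-4H-chromen-4-one
Product: 27 5,7-dihydroxy-2-{3-[5-hydroxy-2-(4-hydroxyphenyl)-7-methoxy-4-oxo-4H-chromen-3-yl]-4-methoxyphenyl}-4H-chromen-4-one
Conditions: H2 (1 atm), Pd/C, THF/MeOH, rt
Reagents that add atoms: none
Why: Hydrogenolysis of the three benzyl aryl ethers over Pd/C should leave the flavone C2=C3 bonds and both aryl methyl ethers intact under these mild conditions.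

**Compound list**

1 | 2-(5-bromo-2-methoxyphenyl)acetic acid | COc1ccc(Br)cc1CC(=O)O | starting material
2 | 1-[2-(5-bromo-2-methoxyphenyl)acetyl]-1H-imidazole | COc1ccc(Br)cc1CC(=O)n1ccnc1 | intermediate
3 | 2-(5-bromo-2-methoxyphenyl)-N-methoxy-N-methylacetamide | COc1ccc(Br)cc1CC(=O)N(C)OC | intermediate
4 | 1-(benzyloxy)-4-bromobenzene | Brc1ccc(OCc2ccccc2)cc1 | starting material
5 | [4-(benzyloxy)phenyl]magnesium bromide | Br[Mg]c1ccc(OCc2ccccc2)cc1 | intermediate
6 | 1-[4-(benzyloxy)phenyl]-2-(5-bromo-2-methoxyphenyl)ethan-1-one | COc1ccc(Br)cc1CC(=O)c1ccc(OCc2ccccc2)cc1 | intermediate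
7 | 1-[4-(benzyloxy)phenyl]-2-(5-bromo-2-methoxyphenyl)butane-1,3-dione (racemic) | COc1ccc(Br)cc1C(C(C)=O)C(=O)c1ccc(OCc2ccccc2)cc1 | intermediate
8 | diethyl oxalate | CCOC(=O)C(=O)OCC | starting material
9 | ethyl 6-[4-(benzyloxy)phenyl]-5-(5-bromo-2-methoxyphenyl)-2,4,6-trioxohexanoate (racemic) | CCOC(=O)C(=O)CC(=O)C(c1cc(Br)ccc1OC)C(=O)c1ccc(OCc2ccccc2)cc1 | intermediate
10 | ethyl 6-[4-(benzyloxy)phenyl]-5-(5-bromo-2-methoxyphenyl)-4-oxo-4H-pyran-2-carboxylate | CCOC(=O)c1cc(=O)c(-c2cc(Br)ccc2OC)c(-c2ccc(OCc3ccccc3)cc2)o1 | intermediate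
11 | 6-[4-(benzyloxy)phenyl]-5-(5-bromo-2-methoxyphenyl)-4-oxo-4H-pyran-2-carboxylic acid | OC(=O)c1cc(=O)c(-c2cc(Br)ccc2OC)c(-c2ccc(OCc3ccccc3)cc2)o1 | intermediate
12 | 6-[4-(benzyloxy)phenyl]-5-(5-bromo-2-methoxyphenyl)-4-oxo-4H-pyran-2-carbonyl chloride | ClC(=O)c1cc(=O)c(-c2cc(Br)ccc2OC)c(-c2ccc(OCc3ccccc3)cc2)o1 | intermediate
13 | 2-[4-(benzyloxy)phenyl]-3-(5-bromo-2-methoxyphenyl)-6-(2-diazoacetyl)-4H-pyran-4-one | [N-]=[N+]=CC(=O)c1cc(=O)c(-c2cc(Br)ccc2OC)c(-c2ccc(OCc3ccccc3)cc2)o1 | intermediate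
14 | chloroacetaldehyde dimethyl acetal (2-chloro-1,1-dimethoxyethane) | COC(CCl)OC | starting material
15 | sodium methoxyacetylide | COC#[C-].[Na+] | intermediate
16 | methoxyacetylene | COC#C | intermediate
17 | 2-[4-(benzyloxy)phenyl]-3-(5-bromo-2-methoxyphenyl)-6-(2-oxoethenyl)-4H-pyran-4-one (pyranonylketene) | O=C=Cc1cc(=O)c(-c2cc(Br)ccc2OC)c(-c2ccc(OCc3ccccc3)cc2)o1 | intermediate
18 | 2-[4-(benzyloxy)phenyl]-3-(5-bromo-2-methoxyphenyl)-6-(2-methoxy-4-oxocyclobut-2-en-1-yl)-4H-pyran-4-one (racemic) | COC1=CC(=O)C1c1cc(=O)c(-c2cc(Br)ccc2OC)c(-c2ccc(OCc3ccccc3)cc2)o1 | intermediate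
19 | 2-[4-(benzyloxy)phenyl]-3-(5-bromo-2-methoxyphenyl)-6-[(1E)-2-methoxy-4-oxobuta-1,3-dien-1-yl]-4H-pyran-4-one (dienylketene) | O=C=C/C(OC)=C\c1cc(=O)c(-c2cc(Br)ccc2OC)c(-c2ccc(OCc3ccccc3)cc2)o1 | intermediate
20 | 2-[4-(benzyloxy)phenyl]-3-(5-bromo-2-methoxyphenyl)-7-methoxy-4H-chromene-4,5(4aH)-dione (racemic keto tautomer of 21) | COC1=CC(=O)C2C(=C1)OC(-c1ccc(OCc3ccccc3)cc1)=C(-c1cc(Br)ccc1OC)C2=O | intermediate
21 | 2-[4-(benzyloxy)phenyl]-3-(5-bromo-2-methoxyphenyl)-5-hydroxy-7-methoxy-4H-chromen-4-one | COc1cc(O)c2c(=O)c(-c3cc(Br)ccc3OC)c(-c3ccc(OCc4ccccc4)cc3)oc2c1 | intermediate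
22 | 3-{2-[4-(benzyloxy)phenyl]-5-hydroxy-7-methoxy-4-oxo-4H-chromen-3-yl}-4-methoxybenzaldehyde | COc1cc(O)c2c(=O)c(-c3cc(C=O)ccc3OC)c(-c3ccc(OCc4ccccc4)cc3)oc2c1 | intermediate
23 | 1-[2,4-bis(benzyloxy)-6-hydroxyphenyl]ethan-1-one | CC(=O)c1c(O)cc(OCc2ccccc2)cc1OCc1ccccc1 | starting material
24 | (2E)-1-[2,4-bis(benzyloxy)-6-hydroxyphenyl]-3-(3-{2-[4-(benzyloxy)phenyl]-5-hydroxy-7-methoxy-4-oxo-4H-chromen-3-yl}-4-methoxyphenyl)prop-2-en-1-one | COc1cc(O)c2c(=O)c(-c3cc(/C=C/C(=O)c4c(O)cc(OCc5ccccc5)cc4OCc4ccccc4)ccc3OC)c(-c3ccc(OCc4ccccc4)cc3)oc2c1 | intermediate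
25 | 5,7-bis(benzyloxy)-2-(3-{2-[4-(benzyloxy)phenyl]-5-hydroxy-7-methoxy-4-oxo-4H-chromen-3-yl}-4-methoxyphenyl)-2,3-dihydro-4H-chromen-4-one (racemic) | COc1cc(O)c2c(=O)c(-c3cc(C4CC(=O)c5c(OCc6ccccc6)cc(OCc6ccccc6)cc5O4)ccc3OC)c(-c3ccc(OCc4ccccc4)cc3)oc2c1 | intermediate
26 | 5,7-bis(benzyloxy)-2-(3-{2-[4-(benzyloxy)phenyl]-5-hydroxy-7-methoxy-4-oxo-4H-chromen-3-yl}-4-methoxyphenyl)-4H-chromen-4-one | COc1cc(O)c2c(=O)c(-c3cc(-c4cc(=O)c5c(OCc6ccccc6)cc(OCc6ccccc6)cc5o4)ccc3OC)c(-c3ccc(OCc4ccccc4)cc3)oc2c1 | intermediate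
27 | 5,7-dihydroxy-2-{3-[5-hydroxy-2-(4-hydroxyphenyl)-7-methoxy-4-oxo-4H-chromen-3-yl]-4-methoxyphenyl}-4H-chromen-4-one | COc1cc(O)c2c(=O)c(-c3cc(-c4cc(=O)c5c(O)cc(O)cc5o4)ccc3OC)c(-c3ccc(O)cc3)oc2c1 | target

**Step count and risks**

Total step count: 12. Longest linear sequence: 11 steps (steps 1–6 and 8–12, from 1); step 7 is a one‑step side branch.

Steps most likely to fail:

1. Step 8. The pyranonylketene may dimerise or be consumed by the phenol already formed before it meets the volatile alkyne, or the dienylketene may fail to close onto the electron‑poor pyranone and decay instead. The fallback uses the classical deoxybenzoin route to 2,3‑diarylchromones; it sets out from 1 and comes back to the route at 21.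
   - Friedel–Crafts acylation of phloroglucinol (benzene‑1,3,5‑triol) with 1 in BF3·OEt2 at 85 °C should give 2-(5-bromo-2-methoxyphenyl)-1-(2,4,6-trihydroxyphenyl)ethan-1-one F1.
   - Heating F1 with commercial 4‑(benzyloxy)benzoyl chloride and K2CO3 in acetone (O‑aroylation, Baker–Venkataraman‑type acyl shift to the benzylic carbon, cyclodehydration) should give 2-[4-(benzyloxy)phenyl]-3-(5-bromo-2-methoxyphenyl)-5-hydroxy-4-oxo-4H-chromen-7-yl 4-(benzyloxy)benzoate F2.
   - K2CO3 in MeOH removes the 7‑O‑aroyl group to give 2-[4-(benzyloxy)phenyl]-3-(5-bromo-2-methoxyphenyl)-5,7-dihydroxy-4H-chromen-4-one F3.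
   - MeI (1 equiv) with K2CO3 in acetone methylates only the free 7‑OH, the 5‑OH being tied up in a hydrogen bond to the C4 carbonyl, which gives 21.

2. Step 4. The second deprotonation of the hindered α‑aryl diketone may stay incomplete, or the nucleophile may add twice to the doubly activated oxalate, so that the trioxo ester does not form cleanly. The fallback needs no strong base; it sets out from 6 and comes back to the route at 11, bypassing steps 3–5.
   - Morpholine and TiCl4 in toluene convert 6 into the enamine 4-{1-[4-(benzyloxy)phenyl]-2-(5-bromo-2-methoxyphenyl)ethenyl}morpholine F4.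
   - Diketene acylates the β‑carbon of F4 and the acetoacetyl enol displaces morpholine on warming with AcOH (the classical enamine–diketene pyranone synthesis), giving 6-[4-(benzyloxy)phenyl]-5-(5-bromo-2-methoxyphenyl)-2-methyl-4H-pyran-4-one F5.
   - SeO2 in dioxane at 100 °C oxidises the activated 2‑methyl group to 6-[4-(benzyloxy)phenyl]-5-(5-bromo-2-methoxyphenyl)-4-oxo-4H-pyran-2-carbaldehyde F6.
   - Pinnick oxidation (NaClO2, NaH2PO4, 2‑methyl‑2‑butene, t‑BuOH/H2O) then gives 11.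

3. Step 10. Hydroxide may open the pyranone ring of flavone 1 during the slow condensation of the electron‑rich aldehyde, or the sparingly soluble phenoxide salts may stall the aldol step. The fallback builds flavone 2 by acyl transfer under non‑nucleophilic base; it sets out from 22 and comes back to the route at 26, bypassing steps 10 and 11.
   - Pinnick oxidation of 22 should give 3-{2-[4-(benzyloxy)phenyl]-5-hydroxy-7-methoxy-4-oxo-4H-chromen-3-yl}-4-methoxybenzoic acid F7.
   - EDC·HCl/DMAP esterification with 23 gives 2-acetyl-3,5-bis(benzyloxy)phenyl 3-{2-[4-(benzyloxy)phenyl]-5-hydroxy-7-methoxy-4-oxo-4H-chromen-3-yl}-4-methoxybenzoate F8.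
   - LiN(SiMe3)2 in THF at −20 °C brings about the Baker–Venkataraman acyl shift to 1-[2,4-bis(benzyloxy)-6-hydroxyphenyl]-3-(3-{2-[4-(benzyloxy)phenyl]-5-hydroxy-7-methoxy-4-oxo-4H-chromen-3-yl}-4-methoxyphenyl)propane-1,3-dione F9.
   - TsOH in toluene at 90 °C cyclodehydrates F9 to 26.

**Further compounds**

F1 | step 8 | 2-(5-bromo-2-methoxyphenyl)-1-(2,4,6-trihydroxyphenyl)ethan-1-one | COc1ccc(Br)cc1CC(=O)c1c(O)cc(O)cc1O
F2 | step 8 | 2-[4-(benzyloxy)phenyl]-3-(5-bromo-2-methoxyphenyl)-5-hydroxy-4-oxo-4H-chromen-7-yl 4-(benzyloxy)benzoate | O=C(Oc1cc(O)c2c(=O)c(-c3cc(Br)ccc3OC)c(-c3ccc(OCc4ccccc4)cc3)oc2c1)c1ccc(OCc2ccccc2)cc1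
F3 | step 8 | 2-[4-(benzyloxy)phenyl]-3-(5-bromo-2-methoxyphenyl)-5,7-dihydroxy-4H-chromen-4-one | Oc1cc(O)c2c(=O)c(-c3cc(Br)ccc3OC)c(-c3ccc(OCc4ccccc4)cc3)oc2c1
F4 | step 4 | 4-{1-[4-(benzyloxy)phenyl]-2-(5-bromo-2-methoxyphenyl)ethenyl}morpholine | COc1ccc(Br)cc1C=C(N1CCOCC1)c1ccc(OCc2ccccc2)cc1
F5 | step 4 | 6-[4-(benzyloxy)phenyl]-5-(5-bromo-2-methoxyphenyl)-2-methyl-4H-pyran-4-one | Cc1cc(=O)c(-c2cc(Br)ccc2OC)c(-c2ccc(OCc3ccccc3)cc2)o1
F6 | step 4 | 6-[4-(benzyloxy)phenyl]-5-(5-bromo-2-methoxyphenyl)-4-oxo-4H-pyran-2-carbaldehyde | O=Cc1cc(=O)c(-c2cc(Br)ccc2OC)c(-c2ccc(OCc3ccccc3)cc2)o1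
F7 | step 10 | 3-{2-[4-(benzyloxy)phenyl]-5-hydroxy-7-methoxy-4-oxo-4H-chromen-3-yl}-4-methoxybenzoic acid | COc1cc(O)c2c(=O)c(-c3cc(C(=O)O)ccc3OC)c(-c3ccc(OCc4ccccc4)cc3)oc2c1
F8 | step 10 | 2-acetyl-3,5-bis(benzyloxy)phenyl 3-{2-[4-(benzyloxy)phenyl]-5-hydroxy-7-methoxy-4-oxo-4H-chromen-3-yl}-4-methoxybenzoate | COc1cc(O)c2c(=O)c(-c3cc(C(=O)Oc4cc(OCc5ccccc5)cc(OCc5ccccc5)c4C(C)=O)ccc3OC)c(-c3ccc(OCc4ccccc4)cc3)oc2c1
F9 | step 10 | 1-[2,4-bis(benzyloxy)-6-hydroxyphenyl]-3-(3-{2-[4-(benzyloxy)phenyl]-5-hydroxy-7-methoxy-4-oxo-4H-chromen-3-yl}-4-methoxyphenyl)propane-1,3-dione | COc1cc(O)c2c(=O)c(-c3cc(C(=O)CC(=O)c4c(O)cc(OCc5ccccc5)cc4OCc4ccccc4)ccc3OC)c(-c3ccc(OCc4ccccc4)cc3)oc2c1
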